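Ring C is cut at C4a–C4, C4–C3 and O1–C2, which splits the flavonol core into a ring A iodoarene, carbon monoxide (C4) and 4-ethynylanisole (C3, C2, ring B). One palladium-catalysed carbonylative alkynylation with 6-endo closure makes all three bonds. It exploits the position of C4a between two oxygen-bearing carbons, C5 and C8a, of which only the C8a oxygen may become O1. The precursor therefore carries iodine on C4a, amine-stable MOM acetals on O5 and O7, the 1,1-dimethylallyl group on C8 and, on O8a alone, an acetate that diethylamine strips in the flask; the same acetate protects the preceding Claisen shift and iodination. The C3 hydroxyl follows by lithiation, borylation and oxidation.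

Key step: step 5

Remark on the chemistry: the acetyl group on O8a is treated as a protecting group of the o-iodophenol, which is regenerated in the flask at the start of the key step. The target has no stereocentre.

Step 1
Reactants: 1 phloroglucinol
Product: 2 3,5-bis(methoxymethoxy)phenol
Conditions: MOMCl (2.0 equiv), K2CO3 (2.5 equiv), acetone, 0 °C → rt; chromatography
Reagents that add atoms: chloromethyl methyl ether, COCCl
Why: Williamson-type O-alkylation with a hard chloromethyl ether goes to oxygen and not to carbon, the three hydroxyls are equivalent so only the degree of substitution has to be sorted, and the mono-, bis- and tris-ethers differ enough in polarity to be separated, the unwanted ones being recyclable by acid hydrolysis.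

Step 2
Reactants: 2 3,5-bis(methoxymethoxy)phenol; 3 1-bromo-3-methylbut-2-ene (prenyl bromide)
Product: 4 1,3-bis(methoxymethoxy)-5-[(3-methylbut-2-en-1-yl)oxy]benzene
Conditions: K2CO3 (1.5 equiv), acetone, reflux
Reagents that add atoms: none
Why: Williamson ether synthesis with a carbonate base in a polar aprotic solvent favours O- over C-allylation of the single phenoxide and runs by SN2 at the primary carbon, so the prenyl unit arrives unrearranged.

Step 3
Reactants: 4 1,3-bis(methoxymethoxy)-5-[(3-methylbut-2-en-1-yl)oxy]benzene
Product: 7 3,5-bis(methoxymethoxy)-2-(2-methylbut-3-en-2-yl)phenyl acetate, via ortho-dienone 5 (not isolated), via Claisen phenol 6 (not isolated)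
Conditions: Ac2O (5 equiv), PhNEt2, 185 °C, sealed tube, Ar
Reagents that add atoms: acetic anhydride, CC(=O)OC(C)=O
Why: Aromatic Claisen rearrangement with acylative trapping, in which the [3,3] shift delivers the tertiary terminus of the prenyl unit to one of two equivalent ortho carbons, the amine and acetic acid buffer speeds enolisation of 5 ahead of a Cope shift to the para carbon, and acetylation of 6 removes the O–H that would otherwise drive the abnormal Claisen isomerisation, dihydrobenzofuran formation and return to the dienone; the stereocentre of 5 is transient and racemic.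

Step 4
Reactants: 7 3,5-bis(methoxymethoxy)-2-(2-methylbut-3-en-2-yl)phenyl acetate
Product: 8 2-iodo-3,5-bis(methoxymethoxy)-6-(2-methylbut-3-en-2-yl)phenyl acetate
Conditions: NIS (1.05 equiv), MeCN, 0 °C → rt, dark
Reagents that add atoms: N-iodosuccinimide, O=C1CCC(=O)N1I
Why: Electrophilic aromatic iodination of a resorcinol-type diether goes to the carbon ortho to one OMOM and para to the other (the future C4a) and not to the carbon pinched between both OMOM groups, one of which is pushed towards it by the tert-alkyl neighbour, while the arene is far more nucleophilic than a monosubstituted alkene on a quaternary carbon and no free hydroxyl is left to drive iodoetherification.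

Step 5
Reactants: 8 2-iodo-3,5-bis(methoxymethoxy)-6-(2-methylbut-3-en-2-yl)phenyl acetate; 9 4-ethynylanisole
Product: 13 5,7-bis(methoxymethoxy)-2-(4-methoxyphenyl)-8-(2-methylbut-3-en-2-yl)-4H-chromen-4-one, via iodophenol 10 (not isolated), via alkynone 11 (not isolated), via enaminone 12 (not isolated)
Conditions: 9 (1.5 equiv), PdCl2(dppf) (5 mol %), Et2NH (solvent), CO (20 bar), 120 °C, autoclave, no copper salt
Reagents that add atoms: carbon monoxide, [C-]#[O+]; diethylamine, CCNCC (atoms held only in intermediate 12)
Why: Diethylamine first aminolyses the only ester to free 10, zerovalent palladium (formed from PdCl2(dppf) under amine and CO) adds to the C4a–I bond, CO inserts to give the aroyl complex of divalent palladium, and amine-assisted alkynylation with reductive elimination forms C4a–C4 and C4–C3 in alkynone 11. Diethylamine then adds to C2 to give enaminone 12, and the C8a phenoxide displaces it by addition–elimination at C2, so that ring C closes in an overall 6-endo-dig mode with formation of O1–C2. The closest known reaction type is the copper-free carbonylative Sonogashira annulation of o-iodophenols, and of their acetates, with terminal arylacetylenes to flavones. The step needs CO insertion ahead of alkynylation, which CO pressure, the absence of copper and the electron-rich, doubly ortho-flanked aryl–palladium bond all favour, and 6-endo instead of 5-exo closure, which the enaminone secures because its only electrophilic carbon is C2. It also needs O8a and not O5 as the ring oxygen, which is settled because the MOM acetals on O5 and O7 are inert to amines, and it needs the alkene to stay out, which follows from a vinyl group that sits meta to C4a on a quaternary carbon, cannot reach the metal and has no allylic hydrogen for chain walking. Should coupling outrun aminolysis, the acetate falls off at the alkynone stage, where the ortho acyl group makes it more labile, and the same flavone results; no stereocentre is formed.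

Step 6
Reactants: 13 5,7-bis(methoxymethoxy)-2-(4-methoxyphenyl)-8-(2-methylbut-3-en-2-yl)-4H-chromen-4-one
Product: 16 3-hydroxy-5,7-bis(methoxymethoxy)-2-(4-methoxyphenyl)-8-(2-methylbut-3-en-2-yl)-4H-chromen-4-one, via 3-lithioflavone 14 (not isolated), via C3 boronate 15 (not isolated)
Conditions: LDA (1.5 equiv), THF, −78 °C; B(OMe)3 (3 equiv), −78 → 0 °C; AcOH, 30% aq H2O2, 0 °C → rt
Reagents that add atoms: hydrogen peroxide, OO; lithium diisopropylamide, [Li]N(C(C)C)C(C)C (lithium held only in 14); trimethyl borate, COB(OC)OC (atoms held only in 15)
Why: Carbonyl-assisted deprotonation of a flavone at C3 by a lithium amide, capture by a borate and peroxide-induced 1,2-migration from boron to oxygen is an established flavone-to-flavonol sequence, C3–H being the only C–H within reach of LDA (C6–H between the two acetals would need an alkyllithium), and neither the vinyl group nor the MOM acetals respond to LDA at −78 °C or to acetic acid-buffered H2O2.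

Step 7
Reactants: 16 3-hydroxy-5,7-bis(methoxymethoxy)-2-(4-methoxyphenyl)-8-(2-methylbut-3-en-2-yl)-4H-chromen-4-one
Product: 17 3,5,7-trihydroxy-2-(4-methoxyphenyl)-8-(2-methylbut-3-en-2-yl)-4H-chromen-4-one (target)
Conditions: HCl (1 M in MeOH), 45 °C
Reagents that add atoms: none
Why: Acid-catalysed transacetalisation to methanol cleaves both aryl MOM acetals (the one on O5 helped by the peri carbonyl) under conditions too weak to protonate a monosubstituted alkene next to a quaternary carbon, so cyclisation onto O7 should not occur and the aryl methyl ether stays intact.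

Compound list
1 | phloroglucinol (benzene-1,3,5-triol) | Oc1cc(O)cc(O)c1 | starting material
2 | 3,5-bis(methoxymethoxy)phenol | COCOc1cc(O)cc(OCOC)c1 | intermediate
3 | 1-bromo-3-methylbut-2-ene (prenyl bromide) | CC(C)=CCBr | starting material
4 | 1,3-bis(methoxymethoxy)-5-[(3-methylbut-2-en-1-yl)oxy]benzene | COCOc1cc(OCC=C(C)C)cc(OCOC)c1 | intermediate
5 | 3,5-bis(methoxymethoxy)-6-(2-methylbut-3-en-2-yl)cyclohexa-2,4-dien-1-one (racemic, formed in the flask) | C=CC(C)(C)C1C(=O)C=C(OCOC)C=C1OCOC | intermediate
6 | 3,5-bis(methoxymethoxy)-2-(2-methylbut-3-en-2-yl)phenol (formed in the flask) | C=CC(C)(C)c1c(O)cc(OCOC)cc1OCOC | intermediate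
7 | 3,5-bis(methoxymethoxy)-2-(2-methylbut-3-en-2-yl)phenyl acetate | C=CC(C)(C)c1c(OC(C)=O)cc(OCOC)cc1OCOC | intermediate
8 | 2-iodo-3,5-bis(methoxymethoxy)-6-(2-methylbut-3-en-2-yl)phenyl acetate | C=CC(C)(C)c1c(OC(C)=O)c(I)c(OCOC)cc1OCOC | intermediate
9 | 4-ethynylanisole (1-ethynyl-4-methoxybenzene) | COc1ccc(C#C)cc1 | starting material
10 | 2-iodo-3,5-bis(methoxymethoxy)-6-(2-methylbut-3-en-2-yl)phenol (formed in the flask) | C=CC(C)(C)c1c(O)c(I)c(OCOC)cc1OCOC | intermediate
11 | 1-[2-hydroxy-4,6-bis(methoxymethoxy)-3-(2-methylbut-3-en-2-yl)phenyl]-3-(4-methoxyphenyl)prop-2-yn-1-one (formed in the flask) | C=CC(C)(C)c1c(O)c(C(=O)C#Cc2ccc(OC)cc2)c(OCOC)cc1OCOC | intermediate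
12 | (E)-3-(diethylamino)-1-[2-hydroxy-4,6-bis(methoxymethoxy)-3-(2-methylbut-3-en-2-yl)phenyl]-3-(4-methoxyphenyl)prop-2-en-1-one (push–pull alkene, geometry labile, formed in the flask) | C=CC(C)(C)c1c(O)c(C(=O)/C=C(/N(CC)CC)c2ccc(OC)cc2)c(OCOC)cc1OCOC | intermediate
13 | 5,7-bis(methoxymethoxy)-2-(4-methoxyphenyl)-8-(2-methylbut-3-en-2-yl)-4H-chromen-4-one | C=CC(C)(C)c1c(OCOC)cc(OCOC)c2c(=O)cc(-c3ccc(OC)cc3)oc12 | intermediate
14 | 3-lithio-5,7-bis(methoxymethoxy)-2-(4-methoxyphenyl)-8-(2-methylbut-3-en-2-yl)-4H-chromen-4-one (formed in the flask) | C=CC(C)(C)c1c(OCOC)cc(OCOC)c2c(=O)c([Li])c(-c3ccc(OC)cc3)oc12 | intermediate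
15 | dimethyl [5,7-bis(methoxymethoxy)-2-(4-methoxyphenyl)-8-(2-methylbut-3-en-2-yl)-4-oxo-4H-chromen-3-yl]boronate (formed in the flask) | C=CC(C)(C)c1c(OCOC)cc(OCOC)c2c(=O)c(B(OC)OC)c(-c3ccc(OC)cc3)oc12 | intermediate
16 | 3-hydroxy-5,7-bis(methoxymethoxy)-2-(4-methoxyphenyl)-8-(2-methylbut-3-en-2-yl)-4H-chromen-4-one | C=CC(C)(C)c1c(OCOC)cc(OCOC)c2c(=O)c(O)c(-c3ccc(OC)cc3)oc12 | intermediate
17 | 3,5,7-trihydroxy-2-(4-methoxyphenyl)-8-(2-methylbut-3-en-2-yl)-4H-chromen-4-one | C=CC(C)(C)c1c(O)cc(O)c2c(=O)c(O)c(-c3ccc(OC)cc3)oc12 | target

Total step count: 7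
Longest linear sequence: 7 steps (1 → 2 → 4 → 7 → 8 → 13 → 16 → 17)

Steps most likely to fail

Step 5.
- **What may go wrong:** Oxidative addition may be sluggish at the electron-rich C–I bond, which is flanked on both sides. Alkynylation may come before CO insertion, the amine may intercept the aroyl complex, the hindered ester may aminolyse slowly, or closure may go 5-exo.
- **Fallback:** It builds the same three bonds without palladium or CO, sets out from 8 and comes back at 11.
  - K2CO3 in MeOH frees iodophenol 10, which is now isolated.
  - iPrMgCl·LiCl (2.2 equiv, THF, −20 → 0 °C) deprotonates the hydroxyl and exchanges the iodine, giving chloromagnesium 2-(chloromagnesio)-3,5-bis(methoxymethoxy)-6-(2-methylbut-3-en-2-yl)phenoxide F1.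
  - This is acylated with N-methoxy-N-methyl-3-(4-methoxyphenyl)prop-2-ynamide F2, made from 9 with n-BuLi and then N-methoxy-N-methylcarbamoyl chloride. The product is alkynone 11.
  - Warming 11 with Et2NH in EtOH then closes ring C through 12 to give 13.

Step 6.
- **What may go wrong:** Deprotonation may occur at a site other than C3. The lithiated pyranone may open by expulsion of the C8a phenoxide, or capture by the borate may be incomplete.
- **Fallback:** It replaces carbanion chemistry by hypervalent-iodine α-hydroxylation, sets out from 13 and comes back at 17.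
  - PhI(OAc)2 and KOH in MeOH (0 °C → rt) add methoxide to C2, oxidise the resulting enolate at C3 and ketalise C4.
  - This gives rac-2,4,4-trimethoxy-5,7-bis(methoxymethoxy)-2-(4-methoxyphenyl)-8-(2-methylbut-3-en-2-yl)chroman-3-ol F3. The 2-OMe/3-OH relationship is assumed cis, and both stereocentres vanish in the next operation.
  - 3 M aq HCl in MeOH at 50 °C then hydrolyses the ketal, eliminates methanol across C2–C3 and removes both MOM groups in one operation.
  - The vinyl group is inert to both reagents.

Step 3.
- **What may go wrong:** The allyl unit may migrate onward to the para carbon by a Cope shift. The prenyl group may be lost thermally as isoprene, or hot Ac2O/AcOH may acetolyse the MOM acetals.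
- **Fallback:** It gives up the ester relay and goes through the free phenol, sets out from 4 and comes back at 10.
  - The rearrangement is run under neutral silylating conditions (N,O-bis(trimethylsilyl)acetamide, PhNEt2, 180 °C). These also mask the O–H as it forms, giving [3,5-bis(methoxymethoxy)-2-(2-methylbut-3-en-2-yl)phenoxy]trimethylsilane F4.
  - K2CO3 in MeOH releases phenol 6, which is now isolated.
  - NIS in CH2Cl2 at −20 °C iodinates the free ortho carbon. This is the less shielded of the two open ring positions, and the phloroglucinol-type ring reacts faster than the alkene. The product is 10.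
  - 10 is charged directly into step 5 in place of 8.

Further compounds
F1 | step 5 | chloromagnesium 2-(chloromagnesio)-3,5-bis(methoxymethoxy)-6-(2-methylbut-3-en-2-yl)phenoxide | C=CC(C)(C)c1c(O[Mg]Cl)c([Mg]Cl)c(OCOC)cc1OCOC
F2 | step 5 | N-methoxy-N-methyl-3-(4-methoxyphenyl)prop-2-ynamide | COc1ccc(C#CC(=O)N(C)OC)cc1
F3 | step 6 | rac-2,4,4-trimethoxy-5,7-bis(methoxymethoxy)-2-(4-methoxyphenyl)-8-(2-methylbut-3-en-2-yl)chroman-3-ol (2-OMe and 3-OH cis, one enantiomer drawn) | C=CC(C)(C)c1c(OCOC)cc(OCOC)c2c1O[C@@](OC)(c3ccc(OC)cc3)[C@H](O)C2(OC)OC
F4 | step 3 | [3,5-bis(methoxymethoxy)-2-(2-methylbut-3-en-2-yl)phenoxy]trimethylsilane | C=CC(C)(C)c1c(O[Si](C)(C)C)cc(OCOC)cc1OCOC
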